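**Retrosynthetic overview**
- Target ⇐ hydrogenation of the β-keto γ-lactone carbonyl ⇐ methyl addition to the ring-B ketone ⇐ one-pot spiro δ-lactone annulation (β-iodoacrylate, then acetone) on a pentacyclic triketo lactone.
- Key disconnection: the pentacyclic cage ⇐ a radical formal [4+2] that forms the bond from the methyl-bearing dione carbon to an exocyclic CH2 and the bond from the adjacent ring-B carbon to a butenolide β-carbon, closing ring C and the bicyclo[2.2.2]octane in one operation.
- Cascade precursor ⇐ enol-dione/butenolide bicycle joined through one CH2 to a cyclohexane-1,3-dione, which silylation and Wittig methylenation turn into a 1-silyloxy diene.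
- Bicycle ⇐ acyclic quaternary 1,3-diketone (malonylation, Knoevenagel, Claisen); quaternary centre ⇐ asymmetric Michael addition of a 2-methyl-1,3-diketone to 2-methylidenecyclohexane-1,3-dione.
- Ring order: B (bought) → E (butenolide) → six-membered enol-dione ring → C and D together (radical step) → A.

Notation: ring A = spiro δ-lactone, B = cyclohexane, C = cyclopentane, D = bicyclo[2.2.2]octane, E = γ-lactone.

Assumption: the route is written for the squaramide pseudo-enantiomer that gives the (S)-configured Michael adduct; the enolisable α-carbon of the β-keto γ-lactone is drawn throughout in the configuration carried into the target.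

**Route**

Step 1
Reactants: 1 pentan-3-one; 2 methyl 2-[(tert-butyldimethylsilyl)oxy]acetate (silyl-protected methyl glycolate)
Product: 3 1-[(tert-butyldimethylsilyl)oxy]-3-methylhexane-2,4-dione (racemic, enolisable)
Conditions: LiN(iPr)2 (2.1 equiv), THF, −78 °C; 2, −78 → 0 °C; AcOH
Reagents that add atoms: none
Why: Crossed Claisen condensation in which the lithium enolate of the symmetrical ketone is C-acylated by the activated α-silyloxy ester and the second equivalent of base removes the product as its diketonate.

Step 2
Reactants: 4 cyclohexane-1,3-dione; 5 formaldehyde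
Product: 6 2-[(phenylsulfonyl)methyl]cyclohexane-1,3-dione
Conditions: PhSO2Na, 37% aq. CH2O, AcOH–H2O, 25 °C
Reagents that add atoms: sodium benzenesulfinate, [Na+].[O-]S(=O)c1ccccc1
Why: Knoevenagel condensation followed by conjugate addition of sulfinate (three-component sulfonylmethylation) stores the self-condensing 2-methylidene-1,3-dione as a stable sulfone.

Step 3
Reactants: 3 1-[(tert-butyldimethylsilyl)oxy]-3-methylhexane-2,4-dione; 6 2-[(phenylsulfonyl)methyl]cyclohexane-1,3-dione
Product: 8 (3S)-1-[(tert-butyldimethylsilyl)oxy]-3-[(2,6-dioxocyclohexyl)methyl]-3-methylhexane-2,4-dione, via 2-methylidenecyclohexane-1,3-dione 7 (not isolated)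
Conditions: quinine- or quinidine-derived 3,5-bis(trifluoromethyl)phenyl squaramide (10 mol%, whichever pseudo-enantiomer leads to (S)-8), K2CO3 (1.5 equiv), toluene–H2O, 0 °C; pH 4 buffer
Reagents that add atoms: none
Why: Proposed new method: base-induced E1cB loss of sulfinate releases acceptor 7 at low concentration while the bifunctional catalyst (amine holds the diketone enol, squaramide N–H bonds hold the dione) directs an asymmetric Michael addition through the only 1,3-dicarbonyl C–H of 3 and sets the quaternary centre as S; the closest known type is squaramide-catalysed addition of 1,3-dicarbonyls to ortho-quinone methides released in situ from 2-(sulfonylmethyl)phenols.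

Step 4
Reactants: 8 (3S)-1-[(tert-butyldimethylsilyl)oxy]-3-[(2,6-dioxocyclohexyl)methyl]-3-methylhexane-2,4-dione
Product: 9 (3S)-3-[(2,6-dioxocyclohexyl)methyl]-1-hydroxy-3-methylhexane-2,4-dione
Conditions: HF·pyridine, THF–pyridine, 0 °C
Reagents that add atoms: none
Why: Fluoride cleavage of the primary silyl ether under buffered, non-nucleophilic conditions that avoid retro-Claisen cleavage of the quaternary 1,3-diketone.

Step 5
Reactants: 9 (3S)-3-[(2,6-dioxocyclohexyl)methyl]-1-hydroxy-3-methylhexane-2,4-dione; 10 methyl 3-chloro-3-oxopropanoate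
Product: 13 (4R)-4-[(2,6-dioxocyclohexyl)methyl]-7-hydroxy-4,6-dimethyl-2-benzofuran-1,5(3H,4H)-dione, via malonate ester 11 (not isolated), via butenolide ester 12 (not isolated)
Conditions: 10 (1.2 equiv), pyridine, DMAP (cat.), CH2Cl2, 0 °C; solvent switch; KOtBu (4.5 equiv), THF–tBuOH, 0 → 45 °C; 1 M HCl
Reagents that add atoms: none
Why: O-acylation (DMAP relays any enol ester on the ring-B dione to the primary alcohol), intramolecular Knoevenagel condensation onto the adjacent ketone and a Claisen (Dieckmann-type) acylation of the ethyl-ketone enolate by the butenolide ester close rings E and the enol-dione ring, driven by formation of the strongly acidic vinylogous acid; the stereocentre is untouched (S becomes R only through changed CIP priorities).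

Step 6
Reactants: 13 (4R)-4-[(2,6-dioxocyclohexyl)methyl]-7-hydroxy-4,6-dimethyl-2-benzofuran-1,5(3H,4H)-dione
Product: 14 (4R)-4,6-dimethyl-4-({6-oxo-2-[(triisopropylsilyl)oxy]cyclohex-1-en-1-yl}methyl)-7-[(triisopropylsilyl)oxy]-2-benzofuran-1,5(3H,4H)-dione
Conditions: iPr3SiOTf (2.3 equiv), Et3N (3 equiv), CH2Cl2, −78 → 0 °C
Reagents that add atoms: triisopropylsilyl trifluoromethanesulfonate, CC(C)[Si](C(C)C)(C(C)C)OS(=O)(=O)C(F)(F)F
Why: Soft-enolisation O-silylation of both vinylogous acids turns ring B into a vinylogous silyl ester with one unhindered electrophilic carbonyl.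

Step 7
Reactants: 14 (4R)-4,6-dimethyl-4-({6-oxo-2-[(triisopropylsilyl)oxy]cyclohex-1-en-1-yl}methyl)-7-[(triisopropylsilyl)oxy]-2-benzofuran-1,5(3H,4H)-dione
Product: 16 (4R)-7-hydroxy-4,6-dimethyl-4-({6-methylidene-2-[(triisopropylsilyl)oxy]cyclohex-1-en-1-yl}methyl)-2-benzofuran-1,5(3H,4H)-dione, via bis-silyl triene 15 (not isolated)
Conditions: Ph3PCH3Br (3.5 equiv), KN(SiMe3)2 (3.3 equiv), THF, 0 → 40 °C; then K2CO3 (0.2 equiv), MeOH, 0 °C, 15 min; pH 5 buffer
Reagents that add atoms: methyltriphenylphosphonium bromide, C[P+](c1ccccc1)(c1ccccc1)c1ccccc1.[Br-]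
Why: Wittig methylenation takes place at the unhindered ring-B carbonyl (the cross-conjugated dienone carbonyl sits next to the quaternary carbon and the lactone is inert) to give the 1-silyloxy diene, and brief methanolysis removes only the ester-like silyl group on the vinylogous acid.

Step 8
Reactants: 16 (4R)-7-hydroxy-4,6-dimethyl-4-({6-methylidene-2-[(triisopropylsilyl)oxy]cyclohex-1-en-1-yl}methyl)-2-benzofuran-1,5(3H,4H)-dione
Product: 18 pentacyclic triketo lactone (rings B–E; ring-B ketone, bridging ketone, β-keto γ-lactone, cis B/C fusion), via cage silyl enol ether 17 (not isolated)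
Conditions: Mn(OAc)3·2H2O (2.2 equiv, in portions), degassed EtOH, 25 °C; then HF·pyridine, THF, 0 → 25 °C
Reagents that add atoms: none
Why: Proposed new method: oxidative free-radical cyclisation in which manganese triacetate oxidises the enolised 2-methyl-1,3-dione to an electrophilic radical that adds 7-endo to the terminal methylene of the electron-rich diene (only the face carrying the CH2 tether is reachable), the nucleophilic siloxyallyl radical then closes transannularly 5-exo onto the butenolide β-carbon (the seven-membered ring holds only its ring-fusion terminus near that carbon) and the lactone radical abstracts hydrogen from ethanol, so both quaternary–quaternary bonds, ring C and ring D form at once with every new centre fixed by the pre-set quaternary carbon and ring strain, and desilylation protonates the enol to the only attainable cis B/C fusion; the closest known type is the manganese triacetate tandem cyclisation of 2-alkyl-1,3-diones (7-endo, then transannular 5-exo).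

Step 9
Reactants: 18 pentacyclic triketo lactone; 19 methyl (2Z)-3-iodoprop-2-enoate; 20 acetone
Product: 22 hexacyclic spiro δ-lactone ketone (ring A closed, ring-B ketone retained), via Z-enoate 21 (not isolated)
Conditions: LiN(SiMe3)2 (2.1 equiv), THF, −78 °C; 19, −78 → −30 °C; LiN(SiMe3)2 (1.1 equiv), −78 °C; acetone (5 equiv), −78 → 0 °C; AcOH
Reagents that add atoms: none
Why: Vinylogous acylation then aldol–lactonisation: the kinetic ring-B ketone enolate (the β-keto lactone is masked as its enolate) undergoes addition–elimination with the β-iodoacrylate, the derived extended enolate adds through its α-carbon to acetone from the exposed convex face (the other face lies over the γ-lactone) and the alkoxide lactonises onto the (Z)-ester, which makes the aldol irreversible and sets the spiro centre with the CMe2–O arm on the exposed face.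

Step 10
Reactants: 22 hexacyclic spiro δ-lactone ketone
Product: 23 ring-B tertiary methyl carbinol (β-keto γ-lactone retained)
Conditions: LiN(SiMe3)2 (1.05 equiv), THF, −78 °C; MeCeCl2 (from MeLi + CeCl3, 3 equiv), −78 → −50 °C; AcOH
Reagents that add atoms: methyllithium, [Li]C
Why: Organocerium 1,2-addition, after masking the β-keto lactone as its enolate, is selective for the ring-B ketone (the bridging ketone lies between two quaternary carbons and the conjugated lactone is a weaker electrophile), and methyl enters equatorially from the exposed face because the axial trajectory is blocked by the 1,3-diaxial cage carbon, giving the axial tertiary alcohol.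

Step 11
Reactants: 23 ring-B tertiary methyl carbinol (β-keto γ-lactone)
Product: 24 CNP0360620.3 (target)
Conditions: RuCl2[(S)-binap] (2 mol%), H2 (50 atm), CH2Cl2–MeOH, 50 °C
Reagents that add atoms: none
Why: Noyori hydrogenation with dynamic kinetic resolution: both carbonyl oxygens of the β-keto lactone chelate ruthenium, hydride is delivered inside the chelate from the lactone-carbonyl side so the hydroxyl ends anti to the lactone carbonyl (R carbinol, matched with the S ligand) while the α-carbon equilibrates through the enol, and the non-chelating bridging ketone and hindered ring-A enoate are left alone.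

**Compound list**

1 | pentan-3-one | CCC(=O)CC | starting material
2 | methyl 2-[(tert-butyldimethylsilyl)oxy]acetate | COC(=O)CO[Si](C)(C)C(C)(C)C | starting material
3 | 1-[(tert-butyldimethylsilyl)oxy]-3-methylhexane-2,4-dione (racemic) | CCC(=O)C(C)C(=O)CO[Si](C)(C)C(C)(C)C | intermediate
4 | cyclohexane-1,3-dione | O=C1CCCC(=O)C1 | starting material
5 | formaldehyde | C=O | starting material
6 | 2-[(phenylsulfonyl)methyl]cyclohexane-1,3-dione | O=C1CCCC(=O)C1CS(=O)(=O)c1ccccc1 | intermediate
7 | 2-methylidenecyclohexane-1,3-dione | C=C1C(=O)CCCC1=O | intermediate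
8 | (3S)-1-[(tert-butyldimethylsilyl)oxy]-3-[(2,6-dioxocyclohexyl)methyl]-3-methylhexane-2,4-dione | CCC(=O)[C@](C)(CC1C(=O)CCCC1=O)C(=O)CO[Si](C)(C)C(C)(C)C | intermediate
9 | (3S)-3-[(2,6-dioxocyclohexyl)methyl]-1-hydroxy-3-methylhexane-2,4-dione | CCC(=O)[C@](C)(CC1C(=O)CCCC1=O)C(=O)CO | intermediate
10 | methyl 3-chloro-3-oxopropanoate | COC(=O)CC(=O)Cl | starting material
11 | (3S)-3-[(2,6-dioxocyclohexyl)methyl]-3-methyl-2,4-dioxohexyl methyl propanedioate | CCC(=O)[C@](C)(CC1C(=O)CCCC1=O)C(=O)COC(=O)CC(=O)OC | intermediate
12 | methyl 4-[(2R)-1-(2,6-dioxocyclohexyl)-2-methyl-3-oxopentan-2-yl]-2-oxo-2,5-dihydrofuran-3-carboxylate | CCC(=O)[C@](C)(CC1C(=O)CCCC1=O)C1=C(C(=O)OC)C(=O)OC1 | intermediate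
13 | (4R)-4-[(2,6-dioxocyclohexyl)methyl]-7-hydroxy-4,6-dimethyl-2-benzofuran-1,5(3H,4H)-dione | CC1=C(O)C2=C(COC2=O)[C@@](C)(CC3C(=O)CCCC3=O)C1=O | intermediate
14 | (4R)-4,6-dimethyl-4-({6-oxo-2-[(triisopropylsilyl)oxy]cyclohex-1-en-1-yl}methyl)-7-[(triisopropylsilyl)oxy]-2-benzofuran-1,5(3H,4H)-dione | CC1=C(O[Si](C(C)C)(C(C)C)C(C)C)C2=C(COC2=O)[C@@](C)(CC3=C(O[Si](C(C)C)(C(C)C)C(C)C)CCCC3=O)C1=O | intermediate
15 | (4R)-4,6-dimethyl-4-({6-methylidene-2-[(triisopropylsilyl)oxy]cyclohex-1-en-1-yl}methyl)-7-[(triisopropylsilyl)oxy]-2-benzofuran-1,5(3H,4H)-dione | CC1=C(O[Si](C(C)C)(C(C)C)C(C)C)C2=C(COC2=O)[C@@](C)(CC3=C(O[Si](C(C)C)(C(C)C)C(C)C)CCCC3=C)C1=O | intermediate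
16 | (4R)-7-hydroxy-4,6-dimethyl-4-({6-methylidene-2-[(triisopropylsilyl)oxy]cyclohex-1-en-1-yl}methyl)-2-benzofuran-1,5(3H,4H)-dione | CC1=C(O)C2=C(COC2=O)[C@@](C)(CC3=C(O[Si](C(C)C)(C(C)C)C(C)C)CCCC3=C)C1=O | intermediate
17 | pentacyclic cage (rings B–E) as the ring-B triisopropylsilyl enol ether; bridging ketone and β-keto γ-lactone present | C2CC[C@]13C[C@]4(C)C(=O)[C@](C)(CC1=C2O[Si](C(C)C)(C(C)C)C(C)C)[C@]31COC(=O)[C@@H]1C4=O | intermediate
18 | pentacyclic triketo lactone (rings B–E; ring-B ketone, bridging ketone, β-keto γ-lactone; cis B/C fusion) | C2CC[C@]13C[C@]4(C)C(=O)[C@](C)(C[C@H]1C2=O)[C@]31COC(=O)[C@@H]1C4=O | intermediate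
19 | methyl (2Z)-3-iodoprop-2-enoate | COC(=O)/C=C\I | starting material
20 | acetone | CC(C)=O | starting material
21 | 18 carrying a (Z)-2-(methoxycarbonyl)ethenyl group on the ring-B α-methylene carbon (epimers at that carbon; used as its lithium dienolate) | C2(/C=C\C(=O)OC)CC[C@]13C[C@]4(C)C(=O)[C@](C)(C[C@H]1C2=O)[C@]31COC(=O)[C@@H]1C4=O | intermediate
22 | hexacyclic spiro δ-lactone ketone (rings A–E; ring-B ketone, bridging ketone, β-keto γ-lactone) | CC1(C)OC(=O)C=C[C@]12CC[C@]13C[C@]4(C)C(=O)[C@](C)(C[C@H]1C2=O)[C@]31COC(=O)[C@@H]1C4=O | intermediate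
23 | ring-B tertiary methyl carbinol of 22 (methyl on the exposed face, hydroxyl axial; β-keto γ-lactone retained) | CC1(C)OC(=O)C=C[C@]12CC[C@]13C[C@]4(C)C(=O)[C@](C)(C[C@H]1[C@@]2(C)O)[C@]31COC(=O)[C@@H]1C4=O | intermediate
24 | CNP0360620.3 | CC1(C)OC(=O)C=C[C@]12CC[C@]13C[C@]4(C)C(=O)[C@](C)(C[C@H]1[C@@]2(C)O)[C@]31COC(=O)[C@@H]1[C@H]4O | target

**Step count**

Total steps: 11. Longest linear sequence: 10 (steps 1 and 3–11; step 2 is a one-step branch).

**Steps most likely to fail, with fallbacks**

Step 8 (radical cascade). Two things can go wrong. The dione radical may attack the fully substituted enol-ether carbon 5-exo instead of the methylene terminus 7-endo. The siloxyallyl radical may be oxidised by manganese triacetate before it closes onto the butenolide. The fallback sets out from 16 and comes back at 18, and reverses the polarity of the first bond formation. Oxidation of the silyl dienol ether with (NH4)2Ce(NO3)6 and NaHCO3 in MeCN at −30 °C gives the diene radical cation. The nucleophilic dione carbon can reach it only at the methylene terminus, and further oxidation with loss of the silyl group gives the bridged enone F1. SmI2 in THF–tBuOH at 0 °C then joins the two β-carbons (ring-B enone and butenolide) across the ring by reductive radical coupling, and protonation gives 18.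

Step 3 (enantioselective Michael addition). An acyclic, unsymmetrical 2-methyl-1,3-diketone may be poorly differentiated by the catalyst. The fallback sets out from 3 and 6 and comes back at 8, and replaces asymmetric catalysis by resolution. The addition is run with K2CO3 alone to give the racemic adduct, the acidic ring-B dione is crystallised as its 1-phenylethylammonium salt F2 (using the amine enantiomer that gives the less soluble salt with the S adduct), and acidification of this salt returns enantiopure 8.

Step 9 (one-pot spiro-lactone annulation). The aldol of a hindered, stabilised enolate with acetone may revert faster than it lactonises, or the extended enolate may react through the ester α-carbon. The fallback sets out from 18 and comes back at 22, and builds the two arms separately. Formylation (HCO2Et, NaH) gives the hydroxymethylene ketone F3. In(OTf)3-catalysed addition of this 1,3-dicarbonyl to propyne puts an isopropenyl group on the exposed face and gives the formyl ketone F4. Still–Gennari olefination of the aldehyde gives the (Z)-enoate F5. Catalytic TfOH then closes ring A by Markovnikov addition of the ester carbonyl to the isopropenyl group, returning 22.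

**Further compounds**

F1 | step 8 | bridged enone: ring-B cyclohexenone whose α- and β-CH2 arms span the two quaternary carbons of the 2-methyl-1,3-dione/butenolide bicycle | O=C1CCCC2=C1C[C@]3(C)C4=C(C(=O)OC4)C(=O)[C@](C)(C2)C3=O
F2 | step 3 | 1-phenylethylammonium salt of 8 (ring-B dione enolate; amine stereochemistry not shown) | CCC(=O)[C@](C)(CC1=C([O-])CCCC1=O)C(=O)CO[Si](C)(C)C(C)(C)C.CC([NH3+])c1ccccc1
F3 | step 9 | hydroxymethylene ketone of 18 (formylated at the ring-B α-methylene carbon) | OC=C2CC[C@]13C[C@]4(C)C(=O)[C@](C)(C[C@H]1C2=O)[C@]31COC(=O)[C@@H]1C4=O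
F4 | step 9 | α-formyl α-isopropenyl ring-B ketone (isopropenyl on the exposed face) | O=C[C@@]2(C(C)=C)CC[C@]13C[C@]4(C)C(=O)[C@](C)(C[C@H]1C2=O)[C@]31COC(=O)[C@@H]1C4=O
F5 | step 9 | (Z)-enoate from F4 (methyl (Z)-acrylate arm and isopropenyl arm on the spiro carbon) | COC(=O)/C=C\[C@@]2(C(C)=C)CC[C@]13C[C@]4(C)C(=O)[C@](C)(C[C@H]1C2=O)[C@]31COC(=O)[C@@H]1C4=O
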